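**Retrosynthetic overview**
1. Sarothralin 16 is cut at the ArC–CH2 bond of the methylene bridge (Mannich/Michael logic) into isobutyrylfilicinic acid 4, a one-carbon aminal and the 2-O-prenylated benzophenone 13.
2. Key disconnection: the C(=O)–Ph bond of 13. The formyl carbon of aldehyde 8 acts as an acyl anion (NHC/Breslow catalysis) and is joined to benzyne, so two natively electrophilic carbons are united under basic, Lewis-acid-free conditions that spare the prenyl ether.
3. Aldehyde 8 comes from 2,4,6-trihydroxybenzaldehyde: chelation-controlled bis-MOM protection leaves only the ortho hydroxyl free for prenylation, which fixes the ether regiochemistry.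
4. 4 comes from phloroglucinol by Friedel–Crafts isobutyrylation and dearomatising gem-dimethylation.
5. Rings: none is built de novo. Both carbocycles are bought as benzenoids; the filicinic ring arises by dearomatisation (step 2) before the fragment union (step 7).

Assumption: the target SMILES has no stereocentre and no stereogenic double bond, so the compound is achiral and no stereocontrol is needed; it is drawn as the enol tautomer given.

**Route**

Step 1
Reactants: 1 phloroglucinol; 2 isobutyryl chloride
Product: 3 phlorisobutyrophenone (2-methyl-1-(2,4,6-trihydroxyphenyl)propan-1-one)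
Conditions: AlCl3 (3.5 equiv), PhNO2/CH2Cl2, 0 °C to 60 °C; aq. HCl work-up
Reagents that add atoms: none
Why: Friedel–Crafts acylation of the symmetrical, highly activated arene stops after one acyl group because the chelated aryl ketone deactivates the ring.

Step 2
Reactants: 3 phlorisobutyrophenone
Product: 4 isobutyrylfilicinic acid (3,5-dihydroxy-6,6-dimethyl-2-(2-methylpropanoyl)cyclohexa-2,4-dien-1-one)
Conditions: NaOMe (3.5 equiv), MeI (2.1 equiv), MeOH, 0 °C to 25 °C; aq. HCl work-up
Reagents that add atoms: iodomethane (CI)
Why: Dearomatising double C-methylation of the phloroglucinol phenoxide at one unsubstituted ring carbon (phenoxide C-alkylation) is the standard entry to acylfilicinic acids, and limiting MeI to two equivalents suppresses tetramethylation.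

Step 3
Reactants: 5 2,4,6-trihydroxybenzaldehyde
Product: 6 2-hydroxy-4,6-bis(methoxymethoxy)benzaldehyde
Conditions: MOMCl (2.2 equiv), N,N-diisopropylethylamine (2.6 equiv), CH2Cl2, 0 °C to 25 °C
Reagents that add atoms: chloromethyl methyl ether (COCCl)
Why: O-alkylation (acetal formation) takes the para hydroxyl and one ortho hydroxyl, while the last hydroxyl is held in a hydrogen bond to the formyl group and stays free.

Step 4
Reactants: 6 2-hydroxy-4,6-bis(methoxymethoxy)benzaldehyde; 7 prenyl bromide (1-bromo-3-methylbut-2-ene)
Product: 8 2,4-bis(methoxymethoxy)-6-(3-methylbut-2-enyloxy)benzaldehyde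
Conditions: K2CO3 (2 equiv), DMF, 25 °C to 50 °C
Reagents that add atoms: none
Why: Williamson etherification of the only free phenol places the prenyl group on the oxygen ortho to the carbonyl carbon, the position direct alkylation of the free triol would not select.

Step 5
Reactants: 8 2,4-bis(methoxymethoxy)-6-(3-methylbut-2-enyloxy)benzaldehyde; 9 2-(trimethylsilyl)phenyl trifluoromethanesulfonate
Product: 12 [2,4-bis(methoxymethoxy)-6-(3-methylbut-2-enyloxy)phenyl](phenyl)methanone, via benzyne 10 (not isolated), via Breslow enaminol 11 (not isolated)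
Conditions: 3-mesityl-4,5-dimethylthiazol-3-ium perchlorate (20 mol %), K2CO3 (40 mol %), KF (3 equiv), 18-crown-6 (3 equiv), THF, 25 °C to 40 °C, 9 (1.5 equiv) added slowly
Reagents that add atoms: none
Why: In this NHC-catalysed hydroacylation of an aryne, the thiazolylidene turns the formyl carbon into a nucleophilic Breslow enaminol (acyl anion equivalent) that adds to electrophilic benzyne and then releases the ketone after proton transfer; the two ortho alkoxy groups block benzoin self-coupling, but the reaction is untested on such a hindered, electron-rich aldehyde.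

Step 6
Reactants: 12 [2,4-bis(methoxymethoxy)-6-(3-methylbut-2-enyloxy)phenyl](phenyl)methanone
Product: 13 [2,4-dihydroxy-6-(3-methylbut-2-enyloxy)phenyl](phenyl)methanone
Conditions: conc. aq. HCl (cat.), MeOH/THF, 25 °C, stopped at full conversion
Reagents that add atoms: none
Why: Acid-catalysed transacetalisation transfers both MOM groups to methanol under conditions mild enough to leave the aryl prenyl ether intact, the MOM ortho to the ketone being especially labile.

Step 7
Reactants: 4 isobutyrylfilicinic acid; 13 [2,4-dihydroxy-6-(3-methylbut-2-enyloxy)phenyl](phenyl)methanone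
Product: 16 sarothralin, via Mannich base 14 (not isolated), via methylene trione 15 (not isolated)
Conditions: a) 4, CH2(NMe2)2 (1.1 equiv), MeCN, 0 °C to 25 °C, 1 h; b) 13 (1.3 equiv), 60 °C, N2; dilute aq. HCl work-up
Reagents that add atoms: bis(dimethylamino)methane (CN(C)CN(C)C)
Why: A Mannich reaction at the only free nucleophilic carbon of 4, then E1cB loss of dimethylamine, gives the quinone-methide-like methylene trione, which the phenoxide of 13 traps by Michael-type C-alkylation at C3, the ring carbon flanked by both hydroxyls.

**Compound list**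

1 | phloroglucinol (benzene-1,3,5-triol) | Oc1cc(O)cc(O)c1 | starting material
2 | isobutyryl chloride (2-methylpropanoyl chloride) | CC(C)C(Cl)=O | starting material
3 | phlorisobutyrophenone, 2-methyl-1-(2,4,6-trihydroxyphenyl)propan-1-one | CC(C)C(=O)c1c(O)cc(O)cc1O | intermediate
4 | isobutyrylfilicinic acid, 3,5-dihydroxy-6,6-dimethyl-2-(2-methylpropanoyl)cyclohexa-2,4-dien-1-one | CC(C)C(=O)C1=C(O)C=C(O)C(C)(C)C1=O | intermediate
5 | 2,4,6-trihydroxybenzaldehyde | O=Cc1c(O)cc(O)cc1O | starting material
6 | 2-hydroxy-4,6-bis(methoxymethoxy)benzaldehyde | O=Cc1c(O)cc(OCOC)cc1OCOC | intermediate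
7 | prenyl bromide, 1-bromo-3-methylbut-2-ene | CC(C)=CCBr | starting material
8 | 2,4-bis(methoxymethoxy)-6-(3-methylbut-2-enyloxy)benzaldehyde | O=Cc1c(OCC=C(C)C)cc(OCOC)cc1OCOC | intermediate
9 | 2-(trimethylsilyl)phenyl trifluoromethanesulfonate | C[Si](C)(C)c1ccccc1OS(=O)(=O)C(F)(F)F | starting material
10 | benzyne (1,2-didehydrobenzene) | C1#CC=CC=C1 | intermediate (not isolated)
11 | Breslow enaminol of 8: 2-{hydroxy[2,4-bis(methoxymethoxy)-6-(3-methylbut-2-enyloxy)phenyl]methylidene}-3-mesityl-4,5-dimethyl-2,3-dihydrothiazole | OC(=C1SC(C)=C(C)N1c1c(C)cc(C)cc1C)c1c(OCC=C(C)C)cc(OCOC)cc1OCOC | intermediate (not isolated)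
12 | [2,4-bis(methoxymethoxy)-6-(3-methylbut-2-enyloxy)phenyl](phenyl)methanone | O=C(c1ccccc1)c1c(OCC=C(C)C)cc(OCOC)cc1OCOC | intermediate
13 | [2,4-dihydroxy-6-(3-methylbut-2-enyloxy)phenyl](phenyl)methanone | O=C(c1ccccc1)c1c(OCC=C(C)C)cc(O)cc1O | intermediate
14 | Mannich base, 4-[(dimethylamino)methyl]-3,5-dihydroxy-6,6-dimethyl-2-(2-methylpropanoyl)cyclohexa-2,4-dien-1-one | CC(C)C(=O)C1=C(O)C(CN(C)C)=C(O)C(C)(C)C1=O | intermediate (not isolated)
15 | methylene trione, 5-hydroxy-2,2-dimethyl-6-methylidene-4-(2-methylpropanoyl)cyclohex-4-ene-1,3-dione | CC(C)C(=O)C1=C(O)C(=C)C(=O)C(C)(C)C1=O | intermediate (not isolated)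
16 | sarothralin, 4-{[3-benzoyl-2,6-dihydroxy-4-(3-methylbut-2-enyloxy)phenyl]methyl}-3,5-dihydroxy-6,6-dimethyl-2-(2-methylpropanoyl)cyclohexa-2,4-dien-1-one (achiral) | CC(C)=CCOc1cc(O)c(CC2=C(O)C(C)(C)C(=O)C(C(=O)C(C)C)=C2O)c(O)c1C(=O)c1ccccc1 | target

**Step count**

Total steps: 7. Longest linear sequence: 5 (steps 3 to 7, from 5); the other branch is steps 1, 2 and 7.

**Three steps most likely to fail, with fallbacks**

Step 5 (most likely to fail). The aldehyde is doubly ortho-substituted and very electron-rich, so the Breslow enaminol may form slowly. Benzyne could then be lost to an ene reaction with the prenyl alkene or to a [2+2] reaction with the carbonyl group. Fallback, setting out from 8: add PhMgBr in THF at 0 °C to give the racemic carbinol [2,4-bis(methoxymethoxy)-6-(3-methylbut-2-enyloxy)phenyl](phenyl)methanol F1. Oxidise F1 with MnO2 in CH2Cl2 at 25 °C, which erases its stereocentre and returns to the route at 12.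

Step 7. Two things can go wrong. The methylene trione 15 may be trapped at C5 of 13 (next to the prenyloxy group) instead of C3, or may undergo a hetero-Diels–Alder reaction with the prenyl alkene. The preference for C3 rests on analogy with C-alkylation of 2,4-dihydroxy-6-alkoxy aryl ketones and is not guaranteed. Fallback, setting out from 4: condense two equivalents of 4 with aqueous formaldehyde to give the crystalline, isolable dimer methylenebis(isobutyrylfilicinic acid) F2. Heat F2 with excess 13 and NaOAc in dioxane. This methylene-exchange reaction ("rottlerone change") releases 15 slowly by retro-Michael cleavage, so it is captured at low concentration by the phenoxide of 13, and the route is rejoined at 16. Any C5 isomer is removed by chromatography; this fallback does not change the intrinsic regioselectivity.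

Step 6. The aryl prenyl ether may be cleaved by the acid needed to remove the para MOM group. Fallback, setting out from 5: alkylate with allyl bromide (2.1 equiv) and K2CO3 in acetone to give 2-hydroxy-4,6-bis(prop-2-enyloxy)benzaldehyde F3. Prenylate F3 with 7 as in step 4 to give 2,4-bis(prop-2-enyloxy)-6-(3-methylbut-2-enyloxy)benzaldehyde F4. Carry out the aryne hydroacylation with 9 as in step 5 to give [2,4-bis(prop-2-enyloxy)-6-(3-methylbut-2-enyloxy)phenyl](phenyl)methanone F5. Remove both allyl groups from F5 with Pd(PPh3)4 (catalytic zerovalent palladium) and morpholine in THF at 25 °C; the unsubstituted allyl ethers ionise much faster than the trisubstituted prenyl ether. This acid-free sequence returns to the route at 13.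

**Further compounds**

F1 | step 5 | [2,4-bis(methoxymethoxy)-6-(3-methylbut-2-enyloxy)phenyl](phenyl)methanol (racemic) | OC(c1ccccc1)c1c(OCC=C(C)C)cc(OCOC)cc1OCOC
F2 | step 7 | methylenebis(isobutyrylfilicinic acid), 4,4'-methylenebis[3,5-dihydroxy-6,6-dimethyl-2-(2-methylpropanoyl)cyclohexa-2,4-dien-1-one] | CC(C)C(=O)C1=C(O)C(CC2=C(O)C(C)(C)C(=O)C(C(=O)C(C)C)=C2O)=C(O)C(C)(C)C1=O
F3 | step 6 | 2-hydroxy-4,6-bis(prop-2-enyloxy)benzaldehyde | O=Cc1c(O)cc(OCC=C)cc1OCC=C
F4 | step 6 | 2,4-bis(prop-2-enyloxy)-6-(3-methylbut-2-enyloxy)benzaldehyde | O=Cc1c(OCC=C(C)C)cc(OCC=C)cc1OCC=C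
F5 | step 6 | [2,4-bis(prop-2-enyloxy)-6-(3-methylbut-2-enyloxy)phenyl](phenyl)methanone | O=C(c1ccccc1)c1c(OCC=C(C)C)cc(OCC=C)cc1OCC=C
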